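A direct plan would add ethynylmagnesium bromide to 4-(benzyloxy)benzaldehyde, join the carbinol to 3,5-bis(benzyloxy)phenol by a Mitsunobu reaction (propargyl aryl ether A1), rearrange A1 thermally to 2H-chromene A2, dihydroxylate to diol A3, oxidise and debenzylate to kaempferol A4, and sulfate A4.
Weak point 1, the thermal propargyl Claisen/oxa-electrocyclisation of A1 to A2: a 1-aryl propargyl aryl ether at 160–180 °C would ionise easily, so benzofuran and C-alkylation paths would compete with ring C closure.
Weak point 2, the dihydroxylation and diol oxidation from A2 through A3: three stereocentres would be set only to be erased, four redox changes at C2–C4 would build no bond, and the diol-to-flavonol oxidation would risk C3–C4 cleavage.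
Weak point 3, the last-step sulfation of A4: three benzyl ethers would be carried and removed only to expose four hydroxyls, so sparing O5 would rest on reagent stoichiometry on the most valuable material.

**Retrosynthetic overview of the new route**
Ring C is bought, not made: comenic acid (5-hydroxy-4-oxo-4H-pyran-2-carboxylic acid) already holds O1, C2, C3–OH, C4=O, C4a and C8a at the final oxidation level, so no stereocentre and no redox correction appears.
Ring B is joined at C2 by Suzuki coupling of the 6-bromo derivative.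
Ring A (C5, C6, C7, C8) is built last by a photochemical Danheiser benzannulation of the pyranonyl diazomethyl ketone with a siloxyacetylene, which forms C8–C8a, C5–C6, C7–C8 and C4a–C5 in one operation.
The feature used is the unsymmetrical oxygenation of ring A: the ketene oxygen (the old carboxyl C=O) becomes the lone free 5-OH peri to C4=O, and the alkyne oxygen becomes O7 as a silyl ether.
O5 is capped in the same flask, so the final sulfation of O3, O7 and O4' is exhaustive instead of selective; the ring order is C (bought), B (attached), A (closed last).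

Key step: step 6

Assumption: the target is drawn as the free tris(hydrogen sulfate); it would be generated cold from its ammonium salt in the last operation and stored as a salt.

**Step 1**
Reactants: 1 comenic acid (5-hydroxy-4-oxo-4H-pyran-2-carboxylic acid)
Product: 2 6-bromo-5-hydroxy-4-oxo-4H-pyran-2-carboxylic acid
Conditions: Br2 (1.05 equiv), H2O, rt
Reagents that add atoms: bromine, BrBr
Why: Electrophilic bromination of the enolic 3-hydroxy-4-pyranone at C6, its only activated free position (ortho to the hydroxyl, next to the ring oxygen), a classical halogenation of comenic acid that marks the future C2.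

**Step 2**
Reactants: 2 6-bromo-5-hydroxy-4-oxo-4H-pyran-2-carboxylic acid
Product: 3 benzyl 5-(benzyloxy)-6-bromo-4-oxo-4H-pyran-2-carboxylate
Conditions: BnBr (2.3 equiv), K2CO3, DMF, rt
Reagents that add atoms: benzyl bromide, BrCc1ccccc1
Why: Double Williamson-type O-alkylation of the carboxylate and the acidic enolic hydroxyl (the future O3) under mild carbonate conditions should mask both acidic sites before the palladium step.

**Step 3**
Reactants: 3 benzyl 5-(benzyloxy)-6-bromo-4-oxo-4H-pyran-2-carboxylate; 4 4-(benzyloxy)phenylboronic acid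
Product: 6 5-(benzyloxy)-6-[4-(benzyloxy)phenyl]-4-oxo-4H-pyran-2-carboxylic acid, via biaryl benzyl ester 5 (not isolated)
Conditions: PdCl2(dppf) (3 mol%), K3PO4, dioxane/H2O (10:1), 70 °C; then LiOH, THF/H2O, 0 °C; aq HCl to pH 2
Reagents that add atoms: lithium hydroxide, [Li+].[OH-]
Why: Suzuki–Miyaura coupling at the C–Br bond of a vinylogous acyl bromide, which should add readily to zerovalent palladium, joins ring B to the future C2, and saponification of the benzyl ester in the same flask lets the acid be purified by acid–base extraction.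

**Step 4**
Reactants: 6 5-(benzyloxy)-6-[4-(benzyloxy)phenyl]-4-oxo-4H-pyran-2-carboxylic acid
Product: 8 3-(benzyloxy)-2-[4-(benzyloxy)phenyl]-6-(diazoacetyl)-4H-pyran-4-one, via acid chloride 7 (not isolated)
Conditions: (COCl)2, DMF (cat.), CH2Cl2, 0 °C to rt; evaporate; CH2N2 (3 equiv), Et2O/THF, 0 °C, dark
Reagents that add atoms: diazomethane, C=[N+]=[N-]; oxalyl chloride, O=C(Cl)C(=O)Cl (chlorine of 7 only)
Why: Acyl chloride formation followed by acylation of diazomethane (first stage of the Arndt–Eistert sequence, excess diazomethane taking up HCl as chloromethane) should give the α-diazo ketone, the pyranone and benzyl ethers being inert to both reagents.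

**Step 5**
Reactants: 9 acetylene
Product: 12 (triisopropylsilyloxy)ethyne, via lithium acetylide 10 (not isolated), via lithium ethynolate 11 (not isolated)
Conditions: n-BuLi, THF, −78 °C; t-BuOOLi (from t-BuOOH, LiN(SiMe3)2), −78 to 0 °C; i-Pr3SiOTf, −78 °C to rt; distillation
Reagents that add atoms: tert-butyl hydroperoxide, CC(C)(C)OO; triisopropylsilyl trifluoromethanesulfonate, CC(C)[Si](C(C)C)(C(C)C)OS(=O)(=O)C(F)(F)F
Why: Electrophilic oxygenation of a lithium acetylide by lithium tert-butyl peroxide gives the ynolate, which the bulky silyl triflate should silylate on oxygen; this general route from 1-alkynes to 1-siloxyalkynes is applied here to the parent acetylide, kept cold so that it does not disproportionate.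

**Step 6**
Reactants: 8 3-(benzyloxy)-2-[4-(benzyloxy)phenyl]-6-(diazoacetyl)-4H-pyran-4-one; 12 (triisopropylsilyloxy)ethyne
Product: 18 3-(benzyloxy)-2-[4-(benzyloxy)phenyl]-4-oxo-7-[(triisopropylsilyl)oxy]-4H-chromen-5-yl acetate, via pyranonylketene 13 (not isolated), via siloxycyclobutenone 14 (not isolated), via dienylketene 15 (not isolated), via 4aH-dienone 16 (not isolated), via 5-hydroxy-7-siloxyflavone 17 (not isolated)
Conditions: 12 (3 equiv), ClCH2CH2Cl (degassed, 0.02 M), hν (blue LEDs, 440 nm), rt; then 80 °C, dark; then Ac2O, Et3N, DMAP (cat.), rt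
Reagents that add atoms: acetic anhydride, CC(=O)OC(C)=O
Why: Irradiation of 8 expels N2 and the Wolff 1,2-shift of the pyranonyl group (forming C8–C8a) gives ketene 13, which adds [2+2] to the electron-rich ynol ether 12 to give cyclobutenone 14 (bonds C5–C6 and C7–C8); heating opens 14 by 4π-electrocyclic cleavage of the old ketene C=C bond to dienylketene 15, which closes onto the free pyranone carbon by 6π-electrocyclization (bond C4a–C5) to dienone 16 and enolises to phenol 17, whose only free hydroxyl is then acetylated in the same flask. The closest known reaction type is the photochemical Wolff variant of the Danheiser benzannulation, in which aryl, heteroaryl and alkenyl diazomethyl ketones combine with alkoxy- and siloxyalkynes to give resorcinol mono-ethers. Ring A, the six-membered carbocycle, closes by a thermal disrotatory six-electron electrocyclization of a dienylketene in which the pyranone C4a=C8a bond serves as the terminal alkene, followed by enolisation to the aromatic ring. No stereocentre remains, because the sp3 carbons of 14 and 16 are transient and lost on aromatisation, and the isomer of 15 that cannot cyclise should revert through 14. The step needs one regiochemistry in the [2+2] addition, which the polarity of the partners secures (nucleophilic terminal CH of 12 to the ketene carbonyl carbon), so that the silyloxy group ends at C7 meta to the ketene-derived 5-OH, and the site of ring closure is unambiguous because the pyranone carbon that carries the ketene has O1 as its other neighbour. Visible light beyond the absorption of the aryl-pyranone and of the 5-hydroxyflavone product is chosen so that only the diazo group is excited.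

**Step 7**
Reactants: 18 3-(benzyloxy)-2-[4-(benzyloxy)phenyl]-4-oxo-7-[(triisopropylsilyl)oxy]-4H-chromen-5-yl acetate
Product: 20 3,7-dihydroxy-2-(4-hydroxyphenyl)-4-oxo-4H-chromen-5-yl acetate (5-O-acetylkaempferol), via 7-O-silyl diol 19 (not isolated)
Conditions: H2 (1 atm), 10% Pd/C, THF/EtOAc, rt; filter; Et3N·3HF, THF, rt
Reagents that add atoms: none
Why: Catalytic hydrogenolysis should remove both benzyl ethers without touching the aryl acetate or the pyranone C2=C3 bond, and the weakly acidic fluoride source then cleaves the aryl silyl ether without the phenoxide build-up that could move the acetyl group.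

**Step 8**
Reactants: 20 3,7-dihydroxy-2-(4-hydroxyphenyl)-4-oxo-4H-chromen-5-yl acetate
Product: 22 kaempferol 3,7,4'-tri-O-sulfate, via 5-O-acetyl trisulfate 21 (not isolated)
Conditions: SO3·pyridine (9 equiv), DMF/pyridine, rt to 40 °C; then NH3 (7 M in MeOH), 0 °C; C18 or Sephadex LH-20 (ammonium salt); sulfonic acid resin (H+ form), H2O, 0 °C, lyophilise
Reagents that add atoms: sulfur trioxide–pyridine complex, O=S(=O)([O-])[n+]1ccccc1
Why: O-sulfation of the phenolic and enolic hydroxyls by an amine–sulfur trioxide complex can be driven to completion with excess reagent because O5 is capped, after which ammonolysis removes the aryl acetate (aryl sulfate monoester anions are stable to base) and cold cation exchange gives the acid form.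

**Compound list**
1 | comenic acid (5-hydroxy-4-oxo-4H-pyran-2-carboxylic acid) | O=C(O)c1cc(=O)c(O)co1 | starting material
2 | 6-bromo-5-hydroxy-4-oxo-4H-pyran-2-carboxylic acid | O=C(O)c1cc(=O)c(O)c(Br)o1 | intermediate
3 | benzyl 5-(benzyloxy)-6-bromo-4-oxo-4H-pyran-2-carboxylate | O=C(OCc1ccccc1)c1cc(=O)c(OCc2ccccc2)c(Br)o1 | intermediate
4 | 4-(benzyloxy)phenylboronic acid | OB(O)c1ccc(OCc2ccccc2)cc1 | starting material
5 | benzyl 5-(benzyloxy)-6-[4-(benzyloxy)phenyl]-4-oxo-4H-pyran-2-carboxylate (not isolated) | O=C(OCc1ccccc1)c1cc(=O)c(OCc2ccccc2)c(-c2ccc(OCc3ccccc3)cc2)o1 | intermediate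
6 | 5-(benzyloxy)-6-[4-(benzyloxy)phenyl]-4-oxo-4H-pyran-2-carboxylic acid | O=C(O)c1cc(=O)c(OCc2ccccc2)c(-c2ccc(OCc3ccccc3)cc2)o1 | intermediate
7 | 5-(benzyloxy)-6-[4-(benzyloxy)phenyl]-4-oxo-4H-pyran-2-carbonyl chloride (not isolated) | O=C(Cl)c1cc(=O)c(OCc2ccccc2)c(-c2ccc(OCc3ccccc3)cc2)o1 | intermediate
8 | 3-(benzyloxy)-2-[4-(benzyloxy)phenyl]-6-(diazoacetyl)-4H-pyran-4-one | [N-]=[N+]=CC(=O)c1cc(=O)c(OCc2ccccc2)c(-c2ccc(OCc3ccccc3)cc2)o1 | intermediate
9 | acetylene | C#C | starting material
10 | lithium acetylide (not isolated) | [Li]C#C | intermediate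
11 | lithium ethynolate (not isolated) | [Li]OC#C | intermediate
12 | (triisopropylsilyloxy)ethyne | C#CO[Si](C(C)C)(C(C)C)C(C)C | intermediate
13 | 3-(benzyloxy)-2-[4-(benzyloxy)phenyl]-6-(2-oxoethenyl)-4H-pyran-4-one (ketene, not isolated) | O=C=Cc1cc(=O)c(OCc2ccccc2)c(-c2ccc(OCc3ccccc3)cc2)o1 | intermediate
14 | racemic 3-(benzyloxy)-2-[4-(benzyloxy)phenyl]-6-{4-oxo-2-[(triisopropylsilyl)oxy]cyclobut-2-en-1-yl}-4H-pyran-4-one (not isolated) | O=C1C=C(O[Si](C(C)C)(C(C)C)C(C)C)C1c1cc(=O)c(OCc2ccccc2)c(-c2ccc(OCc3ccccc3)cc2)o1 | intermediate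
15 | (3E)-4-{5-(benzyloxy)-6-[4-(benzyloxy)phenyl]-4-oxo-4H-pyran-2-yl}-3-[(triisopropylsilyl)oxy]buta-1,3-dien-1-one (ketene and pyranone cis, not isolated) | O=C=C/C(O[Si](C(C)C)(C(C)C)C(C)C)=C\c1cc(=O)c(OCc2ccccc2)c(-c2ccc(OCc3ccccc3)cc2)o1 | intermediate
16 | racemic 3-(benzyloxy)-2-[4-(benzyloxy)phenyl]-7-[(triisopropylsilyl)oxy]-4aH-chromene-4,5-dione (not isolated) | O=C1C=C(O[Si](C(C)C)(C(C)C)C(C)C)C=C2OC(c3ccc(OCc4ccccc4)cc3)=C(OCc3ccccc3)C(=O)C12 | intermediate
17 | 3-(benzyloxy)-2-[4-(benzyloxy)phenyl]-5-hydroxy-7-[(triisopropylsilyl)oxy]-4H-chromen-4-one (not isolated) | O=c1c(OCc2ccccc2)c(-c2ccc(OCc3ccccc3)cc2)oc2cc(O[Si](C(C)C)(C(C)C)C(C)C)cc(O)c12 | intermediate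
18 | 3-(benzyloxy)-2-[4-(benzyloxy)phenyl]-4-oxo-7-[(triisopropylsilyl)oxy]-4H-chromen-5-yl acetate | O=c1c(OCc2ccccc2)c(-c2ccc(OCc3ccccc3)cc2)oc2cc(O[Si](C(C)C)(C(C)C)C(C)C)cc(OC(C)=O)c12 | intermediate
19 | 3-hydroxy-2-(4-hydroxyphenyl)-4-oxo-7-[(triisopropylsilyl)oxy]-4H-chromen-5-yl acetate (not isolated) | O=c1c(O)c(-c2ccc(O)cc2)oc2cc(O[Si](C(C)C)(C(C)C)C(C)C)cc(OC(C)=O)c12 | intermediate
20 | 3,7-dihydroxy-2-(4-hydroxyphenyl)-4-oxo-4H-chromen-5-yl acetate (5-O-acetylkaempferol) | O=c1c(O)c(-c2ccc(O)cc2)oc2cc(O)cc(OC(C)=O)c12 | intermediate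
21 | 5-O-acetylkaempferol 3,7,4'-tris(hydrogen sulfate) (carried as its salt, not isolated) | O=c1c(OS(=O)(=O)O)c(-c2ccc(OS(=O)(=O)O)cc2)oc2cc(OS(=O)(=O)O)cc(OC(C)=O)c12 | intermediate
22 | kaempferol 3,7,4'-tri-O-sulfate | O=c1c(OS(=O)(=O)O)c(-c2ccc(OS(=O)(=O)O)cc2)oc2cc(OS(=O)(=O)O)cc(O)c12 | target

**Step count and risk**
Total steps: 8. Longest linear sequence: 7 (steps 1–4 and 6–8); step 5 is a one-step side branch.

Step 6 (key step). The aryl-pyranone chromophore may sensitise the diazo group, so that carbene side reactions or photorearrangement of the pyranone could outrun the Wolff shift, and the ketene may dimerise before it meets the alkyne. The fallback generates the same ketene without light. Setting out from 8, a Wolff rearrangement catalysed by PhCO2Ag with Et3N in dioxane/H2O should give the homologous acid {5-(benzyloxy)-6-[4-(benzyloxy)phenyl]-4-oxo-4H-pyran-2-yl}acetic acid F1, to be kept below room temperature. Oxalyl chloride would convert it into {5-(benzyloxy)-6-[4-(benzyloxy)phenyl]-4-oxo-4H-pyran-2-yl}acetyl chloride F2. Slow addition of Et3N to F2 in the presence of excess 12 would form ketene 13 by dehydrochlorination. The [2+2] addition and heating at 80–110 °C would rejoin the route at cyclobutenone 14 and continue to 17 and 18.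

Step 5. Monolithium acetylide may disproportionate, the parent ynolate may oligomerise or be silylated on carbon, and the terminal ynol ether may not survive distillation. The fallback uses a carbon-capped ynol ether. Commercial (trimethylsilyl)acetylene would be taken through the same lithiation, peroxide oxygenation and O-silylation, which has close precedent for silylacetylides, to give trimethyl({[tri(propan-2-yl)silyl]oxy}ethynyl)silane F3. Setting out from 8, the benzannulation with F3 should give 3-(benzyloxy)-2-[4-(benzyloxy)phenyl]-5-hydroxy-6-(trimethylsilyl)-7-[(triisopropylsilyl)oxy]-4H-chromen-4-one F4. Ipso-protodesilylation of F4 at C6, which lies between two oxygen-bearing carbons, with CF3CO2H in CH2Cl2 at 0 °C would return to the route at 17, which is then acetylated to 18.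

Step 8. Acetyl transfer among the phenoxides may occur before sulfation is complete, the hindered 3-hydroxyl may be sulfated incompletely, and sulfate may be lost by hydrolysis during the acidic resin passage. The fallback uses masked sulfate diesters. Setting out from 20, 2,2,2-trichloroethyl chlorosulfate with Et3N and DMAP in THF should give the neutral, chromatographable 5-O-acetylkaempferol 3,7,4'-tris(2,2,2-trichloroethyl sulfate) F5. Reductive cleavage of F5 with Zn and HCO2NH4 in MeOH would release the triammonium salt of 21, where the route is rejoined before the NH3/MeOH and resin treatment.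

**Further compounds**
F1 | step 6 | {5-(benzyloxy)-6-[4-(benzyloxy)phenyl]-4-oxo-4H-pyran-2-yl}acetic acid | O=C(O)Cc1cc(=O)c(OCc2ccccc2)c(-c2ccc(OCc3ccccc3)cc2)o1
F2 | step 6 | {5-(benzyloxy)-6-[4-(benzyloxy)phenyl]-4-oxo-4H-pyran-2-yl}acetyl chloride | O=C(Cl)Cc1cc(=O)c(OCc2ccccc2)c(-c2ccc(OCc3ccccc3)cc2)o1
F3 | step 5 | trimethyl({[tri(propan-2-yl)silyl]oxy}ethynyl)silane | C[Si](C)(C)C#CO[Si](C(C)C)(C(C)C)C(C)C
F4 | step 5 | 3-(benzyloxy)-2-[4-(benzyloxy)phenyl]-5-hydroxy-6-(trimethylsilyl)-7-[(triisopropylsilyl)oxy]-4H-chromen-4-one | O=c1c(OCc2ccccc2)c(-c2ccc(OCc3ccccc3)cc2)oc2cc(O[Si](C(C)C)(C(C)C)C(C)C)c([Si](C)(C)C)c(O)c12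
F5 | step 8 | 5-O-acetylkaempferol 3,7,4'-tris(2,2,2-trichloroethyl sulfate) | CC(=O)Oc1cc(OS(=O)(=O)OCC(Cl)(Cl)Cl)cc2oc(-c3ccc(OS(=O)(=O)OCC(Cl)(Cl)Cl)cc3)c(OS(=O)(=O)OCC(Cl)(Cl)Cl)c(=O)c12
A1 | direct plan | racemic 1,3-bis(benzyloxy)-5-({1-[4-(benzyloxy)phenyl]prop-2-yn-1-yl}oxy)benzene | C#CC(Oc1cc(OCc2ccccc2)cc(OCc2ccccc2)c1)c1ccc(OCc2ccccc2)cc1
A2 | direct plan | racemic 5,7-bis(benzyloxy)-2-[4-(benzyloxy)phenyl]-2H-chromene | C1(c2ccc(OCc3ccccc3)cc2)Oc2cc(OCc3ccccc3)cc(OCc3ccccc3)c2C=C1
A3 | direct plan | rac-(2R,3S,4S)-5,7-bis(benzyloxy)-2-[4-(benzyloxy)phenyl]-3,4-dihydro-2H-chromene-3,4-diol | O[C@H]1c2c(OCc3ccccc3)cc(OCc3ccccc3)cc2O[C@H](c2ccc(OCc3ccccc3)cc2)[C@H]1O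
A4 | direct plan | kaempferol | O=c1c(O)c(-c2ccc(O)cc2)oc2cc(O)cc(O)c12
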